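## Retrosynthetic overview

Germacrane numbering is used: lactone O on C6, ring fusion C7 (bears C11), tiglate on C8, CH2 = C9, methyl-bearing carbons C10 and C4, oxiranes C1–C10 and C4–C5.
1. Both oxiranes are removed together. One peripheral double epoxidation of the E,E-cyclodeca-1(10),4-diene 25 should set C1, C10, C4 and C5 in a single event.
2. The ten-membered ring is cut at C9–C10. In 21 an E-alkenyl iodide (C10) and the primary iodide of an iodohydrin (C9/C8) are joined by a nickel-catalysed reductive ring closure.
3. Enabling feature: the homoallylic carbinol array C8(OH)–C9H2–C10(CH3)=C1 beside the trans-fused γ-lactone ring (O, C6, C7, C11, C12). The β-oxygen on C8 rules out a C9 carbanion but not a C9 radical, and the lactone plus the E-C4=C5 alkene hold the C5 and C8 arms gauche so that C9 and C10 can meet.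
4. The lactone is made first by a chair allylboration/lactonisation that relays the one purchased stereocentre (C8, from (R)-glyceraldehyde acetonide) to C7 and C6. Ring order: γ-lactone (step 9), carbocycle (step 12), two oxiranes (step 14).

Key step: step 12

Remark (assumption): (R)-2,3-O-isopropylideneglyceraldehyde 11 is taken as purchased. The C11 configuration drawn for 19–24 is the thermodynamic one (CH2SO2Ph trans to C8) and is erased in step 13.

## Route

Step 1
Reactants: 1 pent-3-yn-1-ol
Product: 2 5-bromopent-2-yne
Conditions: CBr4, PPh3, CH2Cl2, 0 °C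
Reagents that add atoms: carbon tetrabromide BrC(Br)(Br)Br
Why: The Appel bromination displaces the oxyphosphonium ion of the primary alcohol by SN2 under neutral conditions that leave the internal alkyne untouched, and no stereocentre is involved.

Step 2
Reactants: 2 5-bromopent-2-yne; 3 methyl but-2-ynoate
Product: 6 methyl (E)-3-methyloct-2-en-6-ynoate, via pent-3-ynylmagnesium bromide 4 (not isolated), via pent-3-ynylcopper 5 (not isolated)
Conditions: Mg, THF, 35 °C; CuBr·SMe2 (1 equiv), THF/Me2S, −45 °C; 3, −78 °C; aq NH4Cl, −78 °C
Reagents that add atoms: none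
Why: The syn-carbocupration of an alkynoate at low temperature, followed by protonation of the alkenylcopper with retention, places the new chain trans to the ester and so fixes the E geometry of C4=C5.

Step 3
Reactants: 6 methyl (E)-3-methyloct-2-en-6-ynoate
Product: 7 (E)-3-methyloct-2-en-6-yn-1-ol
Conditions: i-Bu2AlH (2.2 equiv), CH2Cl2, −78 °C
Reagents that add atoms: none
Why: The 1,2-reduction of an enoate by i-Bu2AlH gives the allylic alcohol without touching the alkene geometry or the alkyne.

Step 4
Reactants: 7 (E)-3-methyloct-2-en-6-yn-1-ol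
Product: 9 (2E,6E)-7-iodo-3-methylocta-2,6-dien-1-ol, via C,O-bis(zirconocene) species 8 (not isolated)
Conditions: Cp2Zr(H)Cl (2.6 equiv), THF, 25 to 40 °C; I2, THF, −20 °C
Reagents that add atoms: iodine II
Why: In this hydrozirconation/iodinolysis the syn addition equilibrates under excess reagent to the isomer with zirconium on the less hindered, methyl-bearing carbon C10, and iodinolysis with retention gives the E-alkenyl iodide with iodine trans to C2.

Step 5
Reactants: 9 (2E,6E)-7-iodo-3-methylocta-2,6-dien-1-ol
Product: 10 (2E,6E)-7-iodo-3-methylocta-2,6-dienal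
Conditions: MnO2, CH2Cl2, 25 °C
Reagents that add atoms: none
Why: The allylic oxidation with MnO2 is selective for the allylic alcohol and keeps both alkene geometries and the alkenyl iodide.

Step 6
Reactants: 11 (R)-2,2-dimethyl-1,3-dioxolane-4-carbaldehyde
Product: 12 (S)-4-(2,2-dibromovinyl)-2,2-dimethyl-1,3-dioxolane
Conditions: CBr4, PPh3, CH2Cl2, 0 °C
Reagents that add atoms: carbon tetrabromide BrC(Br)(Br)Br
Why: In the first stage of the Corey–Fuchs sequence the Wittig-type dibromoolefination is fast and non-basic, so the α-alkoxy stereocentre (future C8) is not epimerised.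

Step 7
Reactants: 12 (S)-4-(2,2-dibromovinyl)-2,2-dimethyl-1,3-dioxolane
Product: 14 methyl 3-[(4S)-2,2-dimethyl-1,3-dioxolan-4-yl]prop-2-ynoate, via lithium acetylide 13 (not isolated)
Conditions: n-BuLi (2.1 equiv), THF, −78 °C; ClCO2Me, −78 to 0 °C
Reagents that add atoms: methyl chloroformate COC(=O)Cl
Why: In the second stage of the Corey–Fuchs sequence elimination and bromine–lithium exchange give the acetylide, which is acylated by the chloroformate while the propargylic stereocentre stays intact.

Step 8
Reactants: 14 methyl 3-[(4S)-2,2-dimethyl-1,3-dioxolan-4-yl]prop-2-ynoate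
Product: 16 methyl (Z)-3-[(4S)-2,2-dimethyl-1,3-dioxolan-4-yl]-2-[(pinacolatoboryl)methyl]acrylate (dioxolane cis to CO2Me), via alkenylalane 15 (not isolated)
Conditions: i-Bu2AlH, HMPA, THF, 0 °C; ICH2B(pin), 0 to 25 °C
Reagents that add atoms: 2-(iodomethyl)-4,4,5,5-tetramethyl-1,3,2-dioxaborolane ICB1OC(C)(C)C(C)(C)O1
Why: The conjugate syn-hydroalumination of the alkynoate puts hydride on C7 and aluminium on C11, and alkylation of the α-aluminoacrylate by the halomethylboronate with retention gives the allylboronate in which C8 is trans to the CH2B group.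

Step 9
Reactants: 10 (2E,6E)-7-iodo-3-methylocta-2,6-dienal; 16 allylboronate
Product: 18 trans-α-methylene-γ-butyrolactone acetonide, via borate ester 17 (not isolated)
Conditions: Sc(OTf)3 (10 mol %), toluene, 0 to 25 °C
Reagents that add atoms: none
Why: In this Lewis-acid-catalysed allylboration through a closed chair (Zimmerman–Traxler) transition state the boronate geometry puts C8 and the dienyl residue equatorial, which gives the anti adduct and hence the trans-lactone after in-situ lactonisation, while allylic 1,3-strain against the cis ester locks H8 in the alkene plane so that the aldehyde attacks C7 anti to the C8–C9 bond and C8 is relayed to C7 and C6 in one event.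

Step 10
Reactants: 18 trans-α-methylene-γ-butyrolactone acetonide
Product: 20 sulfone diol, via sulfone acetonide 19 (not isolated)
Conditions: PhSO2Na (1.5 equiv), AcOH/H2O 4:1, 40 °C
Reagents that add atoms: sodium benzenesulfinate [Na+].[O-]S(=O)c1ccccc1
Why: The sulfa-Michael addition of benzenesulfinic acid masks the acrylate as a β-sulfonyl lactone (C11 settles trans to C8 and is erased later), and the same aqueous acid hydrolyses the terminal acetonide without touching C8.

Step 11
Reactants: 20 sulfone diol
Product: 21 iodohydrin diiodide (C9–I, C8–OH, C10–I)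
Conditions: I2 (1.1 equiv), PPh3, imidazole, CH2Cl2, 0 °C
Reagents that add atoms: iodine II
Why: This Appel-type iodination activates the unhindered primary C9 hydroxyl much faster than the secondary C8 hydroxyl, works without strong base so that the lactone and sulfone survive, and leaves the C8 configuration untouched.

Step 12
Reactants: 21 iodohydrin diiodide
Product: 22 8β-hydroxy-13-(phenylsulfonyl)germacra-1(10)E,4E-dien-12,6α-olide
Conditions: NiBr2(dme) (30 mol %), 4,4'-di-tert-butyl-2,2'-bipyridine (33 mol %), Mn powder (4 equiv), NaI (0.5 equiv), DMA, 25 °C, 21 added by syringe pump over 20 h (final 2 mM)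
Reagents that add atoms: none
Why: Proposed new method: Zerovalent nickel inserts into the C10–I bond with retention, Mn reduces the alkenylnickel halide to the monovalent state, this centre abstracts the iodine atom from C9 of the same molecule, and collapse of the C9 radical onto nickel gives a trivalent alkyl(alkenyl)nickel that forms C9–C10 by reductive elimination. The closest known reaction type is the intermolecular nickel/bipyridine reductive cross-electrophile coupling of alkenyl halides with primary alkyl iodides, iodohydrins from terminal epoxides included, which keeps the alkene geometry and tolerates free hydroxyl, ester and sulfone groups; what is new is its use to close a medium ring. One ring is closed, the ten-membered carbocycle, in an endo mode (C10 and C1 both end up in the ring) by way of an eleven-membered nickelacycle whose long C–Ni bonds carry less strain than the product, so that the strain of the E,E-cyclodecadiene is paid only in the fast, irreversible reductive elimination. No stereocentre is created: the E geometry of C1=C10 is carried over from 21 by the stereoretentive insertion and elimination, C8 is untouched because the radical sits on the neighbouring CH2, and the crown-shaped ring made here is the element that later fixes C1, C10, C4 and C5. The step needs intra- over intermolecular coupling and survival of the other functions: slow addition and a high nickel loading keep every radical close to its own alkenylnickel, the trans-lactone and the E-C4=C5 alkene hold the two arms gauche, a β-hydroxy radical does not eliminate as a C9 zinc or magnesium species would, the acrylate is masked as the β-sulfone so that the radical finds no acceptor, and the alkenyl iodide reacts with zerovalent nickel much faster than the allylic C6–O lactone bond.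

Step 13
Reactants: 22 macrocyclic alcohol; 23 (E)-2-methylbut-2-enoyl chloride (tigloyl chloride)
Product: 25 8β-tigloyloxygermacra-1(10)E,4E,11(13)-trien-12,6α-olide, via sulfone tiglate 24 (not isolated)
Conditions: 23, DMAP, pyridine, CH2Cl2, 0 to 25 °C; then DBU, 0 °C
Reagents that add atoms: none
Why: The DMAP-catalysed acylation esterifies the C8 alcohol with retention, and the E1cB elimination of benzenesulfinate triggered by DBU then regenerates the exocyclic methylene and erases C11.

Step 14
Reactants: 25 8β-tigloyloxygermacra-1(10)E,4E,11(13)-trien-12,6α-olide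
Product: 27 target 1β,10α:4α,5β-diepoxy-8β-tigloyloxygermacr-11(13)-en-12,6α-olide, via 1(10)-monoepoxide 26 (not isolated)
Conditions: mCPBA (2.5 equiv), CH2Cl2/aq phosphate buffer (pH 8), 0 to 25 °C
Reagents that add atoms: 3-chloroperoxybenzoic acid O=C(OO)c1cccc(Cl)c1
Why: In this Prilezhaev epoxidation the crown conformation of the E,E-cyclodecadiene sets both alkene planes perpendicular to the ring with C14 and C15 on the β face, so only the outer faces are open and syn-stereospecific oxygen transfer should give the 1β,10α and 4α,5β oxiranes (C1, C10, C4, C5 in one event), while the electron-poor tiglate and acrylate alkenes stay inert and the buffer suppresses acid-induced transannular cyclisation.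

## Compound list

1 | pent-3-yn-1-ol | CC#CCCO | starting material
2 | 5-bromopent-2-yne | CC#CCCBr | intermediate
3 | methyl but-2-ynoate | CC#CC(=O)OC | starting material
4 | pent-3-ynylmagnesium bromide | CC#CCC[Mg]Br | intermediate
5 | pent-3-ynylcopper | CC#CCC[Cu] | intermediate
6 | methyl (E)-3-methyloct-2-en-6-ynoate | COC(=O)/C=C(\C)CCC#CC | intermediate
7 | (E)-3-methyloct-2-en-6-yn-1-ol | OC/C=C(\C)CCC#CC | intermediate
8 | C,O-bis(zirconocene) species: O-bound Cp2ZrCl alkoxide, Cp2ZrCl on C10 cis to H1 | Cl[Zr](C1C=CC=C1)(C1C=CC=C1)OC/C=C(\C)CC/C=C(\C)[Zr](Cl)(C1C=CC=C1)C1C=CC=C1 | intermediate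
9 | (2E,6E)-7-iodo-3-methylocta-2,6-dien-1-ol | OC/C=C(\C)CC/C=C(\C)I | intermediate
10 | (2E,6E)-7-iodo-3-methylocta-2,6-dienal | O=C/C=C(\C)CC/C=C(\C)I | intermediate
11 | (R)-2,2-dimethyl-1,3-dioxolane-4-carbaldehyde | O=C[C@H]1COC(C)(C)O1 | starting material
12 | (S)-4-(2,2-dibromovinyl)-2,2-dimethyl-1,3-dioxolane | BrC(Br)=C[C@H]1COC(C)(C)O1 | intermediate
13 | lithium [(4S)-2,2-dimethyl-1,3-dioxolan-4-yl]acetylide | [Li]C#C[C@H]1COC(C)(C)O1 | intermediate
14 | methyl 3-[(4S)-2,2-dimethyl-1,3-dioxolan-4-yl]prop-2-ynoate | COC(=O)C#C[C@H]1COC(C)(C)O1 | intermediate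
15 | α-(diisobutylalumino)acrylate, dioxolane cis to CO2Me | COC(=O)/C([Al](CC(C)C)CC(C)C)=C\[C@H]1COC(C)(C)O1 | intermediate
16 | methyl (Z)-3-[(4S)-2,2-dimethyl-1,3-dioxolan-4-yl]-2-[(pinacolatoboryl)methyl]acrylate, dioxolane cis to CO2Me | COC(=O)/C(CB1OC(C)(C)C(C)(C)O1)=C\[C@H]1COC(C)(C)O1 | intermediate
17 | anti allylboration adduct, C6–O–B(pin) borate of the acrylate ester | C=C(C(=O)OC)[C@@H]([C@H](OB1OC(C)(C)C(C)(C)O1)/C=C(\C)CC/C=C(\C)I)[C@H]1COC(C)(C)O1 | intermediate
18 | 3-methylene-5-[(1E,5E)-6-iodo-2-methylhepta-1,5-dienyl]-4-[(4S)-2,2-dimethyl-1,3-dioxolan-4-yl]dihydrofuran-2-one, H6/H7 trans, C6, C7, C8 arranged as in the target | C=C1C(=O)O[C@H](/C=C(\C)CC/C=C(\C)I)[C@H]1[C@H]1COC(C)(C)O1 | intermediate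
19 | 18 with H on C11 and CH2SO2Ph (C13) trans to C8 | O=S(=O)(c1ccccc1)C[C@@H]1C(=O)O[C@H](/C=C(\C)CC/C=C(\C)I)[C@H]1[C@H]1COC(C)(C)O1 | intermediate
20 | sulfone diol, C7 side chain (1S)-1,2-dihydroxyethyl | O=S(=O)(c1ccccc1)C[C@@H]1C(=O)O[C@H](/C=C(\C)CC/C=C(\C)I)[C@H]1[C@H](O)CO | intermediate
21 | iodohydrin diiodide, C7 side chain (1S)-1-hydroxy-2-iodoethyl | O=S(=O)(c1ccccc1)C[C@@H]1C(=O)O[C@H](/C=C(\C)CC/C=C(\C)I)[C@H]1[C@H](O)CI | intermediate
22 | 8β-hydroxy-13-(phenylsulfonyl)germacra-1(10)E,4E-dien-12,6α-olide | O=S(=O)(c1ccccc1)C[C@@H]1C(=O)O[C@@H]2/C=C(\C)CC/C=C(\C)C[C@@H](O)[C@@H]12 | intermediate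
23 | (E)-2-methylbut-2-enoyl chloride (tigloyl chloride) | C/C=C(\C)C(=O)Cl | starting material
24 | 8β-tigloyloxy-13-(phenylsulfonyl)germacra-1(10)E,4E-dien-12,6α-olide | O=S(=O)(c1ccccc1)C[C@@H]1C(=O)O[C@@H]2/C=C(\C)CC/C=C(\C)C[C@@H](OC(=O)/C(C)=C/C)[C@@H]12 | intermediate
25 | 8β-tigloyloxygermacra-1(10)E,4E,11(13)-trien-12,6α-olide | C=C1C(=O)O[C@@H]2/C=C(\C)CC/C=C(\C)C[C@@H](OC(=O)/C(C)=C/C)[C@@H]12 | intermediate
26 | 1β,10α-epoxy-8β-tigloyloxygermacra-4E,11(13)-dien-12,6α-olide | C=C1C(=O)O[C@@H]2/C=C(\C)CC[C@H]3O[C@]3(C)C[C@@H](OC(=O)/C(C)=C/C)[C@@H]12 | intermediate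
27 | 1β,10α:4α,5β-diepoxy-8β-tigloyloxygermacr-11(13)-en-12,6α-olide (1R,4R,5R,6S,7R,8R,10R) | C=C1C(=O)O[C@H]2[C@H]1[C@H](OC(=O)/C(C)=C/C)C[C@@]1(C)O[C@@H]1CC[C@@]1(C)O[C@H]21 | target

## Step count and risks

Total step count: 14. Longest linear sequence: 11 (steps 1–5, then 9–14).

**Step 12.**
- What may go wrong: oligomerisation through intermolecular coupling, hydrodeiodination at C9 or C10, or loss of iodide and hydroxide from C9/C8 to a terminal alkene.
- Fallback: known chemistry that still closes the ring at C9–C10, now as a polar addition one oxidation level higher.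
- It sets out from diol 20, which is silylated (TESCl, imidazole) to the bis(triethylsilyl) ether F1.
- A Swern oxidation, which attacks only the primary silyl ether, gives the α-silyloxy aldehyde F2.
- A Nozaki–Hiyama–Kishi reaction (CrCl2, cat. NiCl2, DMSO, high dilution) adds the C10 alkenylchromium to the C9 aldehyde and gives the cyclic allylic alcohol F3 as either C9 epimer.
- Both epimers are converted (ClCO2Me, pyridine) into the allylic carbonate F4.
- Palladium-catalysed formate hydrogenolysis of the Tsuji–Trost type (Pd(OAc)2, PBu3, HCO2NH4) funnels both epimers into the silyl ether F5, because hydride goes to the more hindered allyl terminus C9.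
- HF·pyridine then comes back to the route at alcohol 22.

**Step 9.**
- What may go wrong: poor facial selectivity at C7 relative to C8, or sluggish addition of the hindered boronate.
- Fallback: a move from substrate control to catalyst control. It sets out from 10 and 16, which are combined under a chiral BINOL-derived phosphoric acid bearing 3,3'-bis(2,4,6-triisopropylphenyl) groups.
- The catalyst enantiomer is chosen so that the activated boronate attacks the aldehyde face that leads to the C6 configuration of 18.
- Since the chair ties C7 to C6, the pair is then fixed whatever the bias of C8. Lactonisation comes back to the route at 18, and no new compound is made.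

**Step 8.**
- What may go wrong: erosion of the alkene geometry of the α-aluminoacrylate through its allenolate form during the slow alkylation.
- Fallback: the trapping is separated from the carbon–carbon bond formation. It sets out from 14, whose alkenylalane 15 is quenched at low temperature with I2, a fast and stereoretentive event, to give the (E)-α-iodoacrylate F6.
- ICH2B(pin) and zinc dust give (pinacolatoboryl)methylzinc iodide F7.
- A stereoretentive Negishi coupling of F6 with F7 (Pd(PPh3)4, THF) comes back to the route at 16.

## Further compounds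

F1 | step 12 | bis(triethylsilyl) ether of 20 | O=S(=O)(c1ccccc1)C[C@@H]1C(=O)O[C@H](/C=C(\C)CC/C=C(\C)I)[C@H]1[C@H](O[Si](CC)(CC)CC)CO[Si](CC)(CC)CC
F2 | step 12 | C9 aldehyde with C8–OTES | O=S(=O)(c1ccccc1)C[C@@H]1C(=O)O[C@H](/C=C(\C)CC/C=C(\C)I)[C@H]1[C@H](O[Si](CC)(CC)CC)C=O
F3 | step 12 | cyclic allylic alcohol, C9–OH (both epimers), C8–OTES | O=S(=O)(c1ccccc1)C[C@@H]1C(=O)O[C@@H]2/C=C(\C)CC/C=C(\C)C(O)[C@@H](O[Si](CC)(CC)CC)[C@@H]12
F4 | step 12 | C9 methyl carbonate of F3 | O=S(=O)(c1ccccc1)C[C@@H]1C(=O)O[C@@H]2/C=C(\C)CC/C=C(\C)C(OC(=O)OC)[C@@H](O[Si](CC)(CC)CC)[C@@H]12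
F5 | step 12 | triethylsilyl ether of 22 | O=S(=O)(c1ccccc1)C[C@@H]1C(=O)O[C@@H]2/C=C(\C)CC/C=C(\C)C[C@@H](O[Si](CC)(CC)CC)[C@@H]12
F0 | step 9 | none | none
F6 | step 8 | methyl (E)-2-iodo-3-[(4S)-2,2-dimethyl-1,3-dioxolan-4-yl]acrylate | COC(=O)/C(I)=C\[C@H]1COC(C)(C)O1
F7 | step 8 | (pinacolatoboryl)methylzinc iodide | I[Zn]CB1OC(C)(C)C(C)(C)O1
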